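**Plan**

Ring B is numbered C1 (ketone carbon), C2 (OH), C3 (H), C4 (CH3), C5 (OCH3), C6 (CH2OAc); ring A is the 2,6-dimethoxyphenyl group. C1 and C2 of ring B carry an aroyl group and a free phenol side by side, so both can be installed at once by adding a carboxylic acid across a C1≡C2 aryne.
Retrosynthetic cuts, in order: the acetate O–C(=O) bond; then C1–C(=O) and C2–O of ring B together (aryne plus ring A acid); then, in the aryne precursor, C1–Si, the triflate O–S bond, the C6–CH2O carbon and C1–Br.
Forward: 4-methoxy-3-methylphenol 1 already holds the C2 oxygen, the C4 methyl and the C5 methoxy group. It is brominated at C1 and formylated at C6 (then reduced and MOM-protected), and the bromine is traded for silicon while the C2 oxygen is triflated.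
The aryne released from this silyl triflate is joined to 2,6-dimethoxybenzoic acid 2; MOM removal and acetylation of the benzylic alcohol finish the synthesis.
No ring is formed at any stage (both benzene rings are bought) and the target has no stereocentre, so there is no stereochemistry to control.

Key step: step 8

Assumption: 1 and 2 are taken to be catalogue compounds.

**Route**

Step 1
Reactants: 1 4-methoxy-3-methylphenol
Product: 3 2-bromo-4-methoxy-5-methylphenol
Conditions: NBS, CH2Cl2, −20 to 0 °C
Reagents that add atoms: N-bromosuccinimide O=C1CCC(=O)N1Br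
Why: Electrophilic aromatic bromination of a phenol: the free OH directs NBS to its ortho positions, and the one para to the methyl group (C1) is open whereas the other (C3) is wedged between OH and CH3.

Step 2
Reactants: 3 2-bromo-4-methoxy-5-methylphenol
Product: 4 (2-bromo-4-methoxy-5-methylphenoxy)(tert-butyl)dimethylsilane
Conditions: TBSCl, imidazole, DMF, rt
Reagents that add atoms: tert-butyldimethylsilyl chloride CC(C)(C)[Si](C)(C)Cl
Why: Silyl ether formation (silylation of a phenol) masks the acidic OH for the amide-base step with a group that is a poor metalation director and is later removed by fluoride without harm to an acetal.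

Step 3
Reactants: 4 (2-bromo-4-methoxy-5-methylphenoxy)(tert-butyl)dimethylsilane
Product: 6 2-bromo-3-[(tert-butyldimethylsilyl)oxy]-6-methoxy-5-methylbenzaldehyde, via aryllithium 5 (not isolated)
Conditions: LiN(iPr)2, THF, −78 °C; DMF, −78 °C; AcOH
Reagents that add atoms: N,N-dimethylformamide CN(C)C=O
Why: Directed ortho-lithiation followed by formylation with DMF: the C6 hydrogen is the only one flanked by Br and OCH3 and is removed by the lithium amide without bromine–lithium exchange, and the aryllithium is trapped at −78 °C before it can lose LiBr.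

Step 4
Reactants: 6 2-bromo-3-[(tert-butyldimethylsilyl)oxy]-6-methoxy-5-methylbenzaldehyde
Product: 7 {2-bromo-3-[(tert-butyldimethylsilyl)oxy]-6-methoxy-5-methylphenyl}methanol
Conditions: NaBH4, THF/MeOH, 0 °C
Reagents that add atoms: none
Why: Borohydride reduction of an aromatic aldehyde to the benzylic alcohol, which leaves the aryl bromide and the aryl silyl ether untouched at 0 °C.

Step 5
Reactants: 7 {2-bromo-3-[(tert-butyldimethylsilyl)oxy]-6-methoxy-5-methylphenyl}methanol
Product: 8 tert-butyl{2-bromo-4-methoxy-3-[(methoxymethoxy)methyl]-5-methylphenoxy}dimethylsilane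
Conditions: MOMCl, iPr2NEt, CH2Cl2, 0 °C to rt
Reagents that add atoms: chloromethyl methyl ether COCCl
Why: O-Alkylation of the primary alcohol with MOMCl and an amine base (acetal protection) gives an ether that is inert to fluoride and has no carbonyl group and no acidic C–H within reach of the later C1 aryl anion.

Step 6
Reactants: 8 tert-butyl{2-bromo-4-methoxy-3-[(methoxymethoxy)methyl]-5-methylphenoxy}dimethylsilane
Product: 9 2-bromo-4-methoxy-3-[(methoxymethoxy)methyl]-5-methylphenol
Conditions: Bu4NF, AcOH, THF, 0 °C
Reagents that add atoms: none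
Why: Fluoride-induced desilylation of an aryl silyl ether, buffered with AcOH, frees the C2 phenol while the MOM acetal and the C–Br bond stay intact.

Step 7
Reactants: 9 2-bromo-4-methoxy-3-[(methoxymethoxy)methyl]-5-methylphenol
Product: 13 4-methoxy-3-[(methoxymethoxy)methyl]-5-methyl-2-(trimethylsilyl)phenyl trifluoromethanesulfonate, via aryl trimethylsilyl ether 10 (not isolated), via aryllithium 11 (not isolated), via lithium phenolate 12 (not isolated)
Conditions: HN(SiMe3)2, THF, 70 °C; evaporate; n-BuLi, THF, −100 to −78 °C; Tf2O, −100 to −78 °C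
Reagents that add atoms: hexamethyldisilazane C[Si](C)(C)N[Si](C)(C)C; trifluoromethanesulfonic anhydride O=S(=O)(OS(=O)(=O)C(F)(F)F)C(F)(F)F
Why: O-Silylation, bromine–lithium exchange and 1,3 O-to-C silyl shift (retro-Brook rearrangement), then O-triflation of the lithium phenolate is the standard one-flask route from ortho-bromophenols to ortho-silylaryl triflates, and the exchange at −100 °C is faster than any deprotonation next to the MOM ether.

Step 8
Reactants: 13 4-methoxy-3-[(methoxymethoxy)methyl]-5-methyl-2-(trimethylsilyl)phenyl trifluoromethanesulfonate; 2 2,6-dimethoxybenzoic acid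
Product: 16 (2,6-dimethoxyphenyl){2-hydroxy-5-methoxy-6-[(methoxymethoxy)methyl]-4-methylphenyl}methanone, via caesium 2,6-dimethoxybenzoate 14 (not isolated), via aryne 15 (not isolated)
Conditions: 2 (1.2 equiv), CsF (4 equiv), THF, 125 °C, sealed tube
Reagents that add atoms: none
Why: CsF turns acid 2 into carboxylate 14 and strips the trimethylsilyl group from C1 of 13 with loss of triflate from C2, which releases aryne 15; a carboxylate oxygen adds to C2, and the C1 aryl anion so formed attacks the adjacent ester carbonyl to a benzoxetene alkoxide that opens to the C1 ketone and the C2 phenoxide. The closest known reaction type is the fluoride-mediated insertion of arynes into the C–O bond of carboxylic acids (aryne 1,2-difunctionalisation with O-to-C acyl transfer), which gives ortho-hydroxyaryl ketones. The four-membered ring arises by 4-exo-trig attack and is only transient, so no ring is kept, and no stereocentre is created. The step needs O-attack at C2 and not at C1: C1 is screened by the CH2OMOM group on C6 whereas C2 has only the C3 hydrogen beside it, and the sigma-withdrawing CH2O group on C6 and the OCH3 on C5 favour negative charge at C1. It also needs acyl transfer to outrun protonation of the C1 anion, for which the aprotic medium, the excess CsF as proton sink and the high temperature are chosen; the di-ortho-substituted benzoate carbonyl is reached only intramolecularly. The MOM ether offers the C1 anion neither a carbonyl group nor an acidic C–H, which an acetate on C6 would.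

Step 9
Reactants: 16 (2,6-dimethoxyphenyl){2-hydroxy-5-methoxy-6-[(methoxymethoxy)methyl]-4-methylphenyl}methanone
Product: 17 (2,6-dimethoxyphenyl)[2-hydroxy-6-(hydroxymethyl)-5-methoxy-4-methylphenyl]methanone
Conditions: 2 M HCl (aq), THF, 40 °C
Reagents that add atoms: none
Why: Acid-catalysed hydrolysis of the MOM acetal; water in place of an alcohol cosolvent rules out ketal formation, and the ketone, twisted between two doubly ortho-substituted rings and hydrogen-bonded to the C2 OH, should resist attack by the freed CH2OH at 40 °C.

Step 10
Reactants: 17 (2,6-dimethoxyphenyl)[2-hydroxy-6-(hydroxymethyl)-5-methoxy-4-methylphenyl]methanone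
Product: 18 preacredinone A ([2-(2,6-dimethoxybenzoyl)-3-hydroxy-6-methoxy-5-methylphenyl]methyl acetate)
Conditions: Ac2O (1.1 equiv), pyridine, CH2Cl2, 0 °C
Reagents that add atoms: acetic anhydride CC(=O)OC(C)=O
Why: O-Acylation with acetic anhydride and pyridine should take the primary benzylic alcohol first, because the C2 phenol is tied up in a hydrogen bond to the ketone and shielded by the aroyl group (the known inertness of chelated ortho-acylphenols).

**Compound list**

1 | 4-methoxy-3-methylphenol | COc1ccc(O)cc1C | starting material
2 | 2,6-dimethoxybenzoic acid | COc1cccc(OC)c1C(=O)O | starting material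
3 | 2-bromo-4-methoxy-5-methylphenol | COc1cc(Br)c(O)cc1C | intermediate
4 | (2-bromo-4-methoxy-5-methylphenoxy)(tert-butyl)dimethylsilane | COc1cc(Br)c(O[Si](C)(C)C(C)(C)C)cc1C | intermediate
5 | {2-bromo-3-[(tert-butyldimethylsilyl)oxy]-6-methoxy-5-methylphenyl}lithium (not isolated) | COc1c([Li])c(Br)c(O[Si](C)(C)C(C)(C)C)cc1C | intermediate
6 | 2-bromo-3-[(tert-butyldimethylsilyl)oxy]-6-methoxy-5-methylbenzaldehyde | COc1c(C=O)c(Br)c(O[Si](C)(C)C(C)(C)C)cc1C | intermediate
7 | {2-bromo-3-[(tert-butyldimethylsilyl)oxy]-6-methoxy-5-methylphenyl}methanol | COc1c(CO)c(Br)c(O[Si](C)(C)C(C)(C)C)cc1C | intermediate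
8 | tert-butyl{2-bromo-4-methoxy-3-[(methoxymethoxy)methyl]-5-methylphenoxy}dimethylsilane | COCOCc1c(OC)c(C)cc(O[Si](C)(C)C(C)(C)C)c1Br | intermediate
9 | 2-bromo-4-methoxy-3-[(methoxymethoxy)methyl]-5-methylphenol | COCOCc1c(OC)c(C)cc(O)c1Br | intermediate
10 | {2-bromo-4-methoxy-3-[(methoxymethoxy)methyl]-5-methylphenoxy}trimethylsilane (not isolated) | COCOCc1c(OC)c(C)cc(O[Si](C)(C)C)c1Br | intermediate
11 | {3-methoxy-2-[(methoxymethoxy)methyl]-4-methyl-6-[(trimethylsilyl)oxy]phenyl}lithium (not isolated) | COCOCc1c(OC)c(C)cc(O[Si](C)(C)C)c1[Li] | intermediate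
12 | lithium 4-methoxy-3-[(methoxymethoxy)methyl]-5-methyl-2-(trimethylsilyl)phenolate (not isolated) | COCOCc1c(OC)c(C)cc([O-])c1[Si](C)(C)C.[Li+] | intermediate
13 | 4-methoxy-3-[(methoxymethoxy)methyl]-5-methyl-2-(trimethylsilyl)phenyl trifluoromethanesulfonate | COCOCc1c([Si](C)(C)C)c(OS(=O)(=O)C(F)(F)F)cc(C)c1OC | intermediate
14 | caesium 2,6-dimethoxybenzoate (not isolated) | COc1cccc(OC)c1C(=O)[O-].[Cs+] | intermediate
15 | 4-methoxy-3-[(methoxymethoxy)methyl]-5-methyl-1,2-didehydrobenzene (aryne, not isolated) | COCOCC1=C(OC)C(C)=CC#C1 | intermediate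
16 | (2,6-dimethoxyphenyl){2-hydroxy-5-methoxy-6-[(methoxymethoxy)methyl]-4-methylphenyl}methanone | COCOCc1c(C(=O)c2c(OC)cccc2OC)c(O)cc(C)c1OC | intermediate
17 | (2,6-dimethoxyphenyl)[2-hydroxy-6-(hydroxymethyl)-5-methoxy-4-methylphenyl]methanone | COc1cccc(OC)c1C(=O)c1c(O)cc(C)c(OC)c1CO | intermediate
18 | preacredinone A, [2-(2,6-dimethoxybenzoyl)-3-hydroxy-6-methoxy-5-methylphenyl]methyl acetate | COc1cccc(OC)c1C(=O)c1c(O)cc(C)c(OC)c1COC(C)=O | target

**Step count**

Total: 10 steps. Longest linear sequence: 10 steps (1 to 18); acid 2 is used as bought in step 8.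

**Steps most likely to fail**

Step 8. The carboxylate may add to C1 as well as to C2 of the aryne, since the bias exerted by a CH2O substituent is modest. The C1 aryl anion may also pick up a proton before it reaches the crowded ester carbonyl, so that O-arylation stops short of acyl transfer. Capture of the aryne by an acetal oxygen of the MOM group, or by the product phenoxide, would drain material further.
The fallback sets out from bromophenol 9 and acid 2 and returns at ketone 16. Acid 2 is converted with (COCl)2 and catalytic DMF in CH2Cl2 into 2,6-dimethoxybenzoyl chloride F1. This acylates 9 (Et3N, catalytic 4-(dimethylamino)pyridine, CH2Cl2) to give 2-bromo-4-methoxy-3-[(methoxymethoxy)methyl]-5-methylphenyl 2,6-dimethoxybenzoate F2. Bromine–lithium exchange with n-BuLi in THF at −100 °C should give the C1 aryllithium, 2-lithio-4-methoxy-3-[(methoxymethoxy)methyl]-5-methylphenyl 2,6-dimethoxybenzoate F3. F3 should undergo the same 1,3 O-to-C acyl shift (anionic Fries-type rearrangement started by halogen–metal exchange) and give 16 after an AcOH quench. The C2–O bond is in place before C1 is metalated, so the regiochemistry is fixed, no proton source is present, and the hindered ester resists direct attack by n-BuLi.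

Step 10. The C2 phenol may be acylated alongside the benzylic alcohol, or the alcohol, which sits between OCH3 and the aroyl group, may react too slowly for the selectivity to hold.
The fallback sets out from diol 17 and returns at target 18. Both hydroxyl groups are acetylated with excess Ac2O, pyridine and catalytic 4-(dimethylamino)pyridine at rt to give 3-[(acetyloxy)methyl]-2-(2,6-dimethoxybenzoyl)-4-methoxy-5-methylphenyl acetate F4. The aryl acetate alone is then cleaved by aminolysis with pyrrolidine in CH2Cl2 at 0 °C, since amines attack phenyl esters far faster than alkyl esters.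

Step 7. n-BuLi may attack silicon of the trimethylsilyl ether in place of bromine–lithium exchange, which returns the phenol without silicon on C1. The C1 anion may also be protonated before the silyl shift, as three operations are run in one flask on the most crowded ring carbon.
The fallback sets out from silyl ether 8 (so that step 6 is bypassed as well) and returns at silyl triflate 13. Bromine–lithium exchange on 8 with n-BuLi in THF at −78 °C should give {6-[(tert-butyldimethylsilyl)oxy]-3-methoxy-2-[(methoxymethoxy)methyl]-4-methylphenyl}lithium F5. Trapping at once with Me3SiCl gives tert-butyl{4-methoxy-3-[(methoxymethoxy)methyl]-5-methyl-2-(trimethylsilyl)phenoxy}dimethylsilane F6. Bu4NF and AcOH in THF at 0 °C free 4-methoxy-3-[(methoxymethoxy)methyl]-5-methyl-2-(trimethylsilyl)phenol F7, and Tf2O with pyridine in CH2Cl2 at 0 °C converts it into 13. Silicon is delivered intermolecularly to an aryllithium whose own silyl ether is too hindered to be attacked, and the triflation is done separately on an isolated phenol.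

**Further compounds**

F1 | step 8 | 2,6-dimethoxybenzoyl chloride | COc1cccc(OC)c1C(Cl)=O
F2 | step 8 | 2-bromo-4-methoxy-3-[(methoxymethoxy)methyl]-5-methylphenyl 2,6-dimethoxybenzoate | COCOCc1c(OC)c(C)cc(OC(=O)c2c(OC)cccc2OC)c1Br
F3 | step 8 | 2-lithio-4-methoxy-3-[(methoxymethoxy)methyl]-5-methylphenyl 2,6-dimethoxybenzoate | COCOCc1c(OC)c(C)cc(OC(=O)c2c(OC)cccc2OC)c1[Li]
F4 | step 10 | 3-[(acetyloxy)methyl]-2-(2,6-dimethoxybenzoyl)-4-methoxy-5-methylphenyl acetate | COc1cccc(OC)c1C(=O)c1c(OC(C)=O)cc(C)c(OC)c1COC(C)=O
F5 | step 7 | {6-[(tert-butyldimethylsilyl)oxy]-3-methoxy-2-[(methoxymethoxy)methyl]-4-methylphenyl}lithium | COCOCc1c(OC)c(C)cc(O[Si](C)(C)C(C)(C)C)c1[Li]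
F6 | step 7 | tert-butyl{4-methoxy-3-[(methoxymethoxy)methyl]-5-methyl-2-(trimethylsilyl)phenoxy}dimethylsilane | COCOCc1c(OC)c(C)cc(O[Si](C)(C)C(C)(C)C)c1[Si](C)(C)C
F7 | step 7 | 4-methoxy-3-[(methoxymethoxy)methyl]-5-methyl-2-(trimethylsilyl)phenol | COCOCc1c(OC)c(C)cc(O)c1[Si](C)(C)C
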